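**Plan**
- The retrosynthesis first strips the acetal protecting groups, then cuts the two ring B prenyl bonds C2'–CH2 and C6'–CH2 in a single operation, and last traces the C8–CH2 bond back to a prenyl ether on O5. The flavonol skeleton is never cut and comes from quercetin.
- What permits the double cut: C2' and C6' are the two ring B carbons flanking C1'. A metal held on O3 of ring C therefore reaches either C–H through a six-membered metallacycle (metal, O3, C3, C2, C1', C2' or C6'). The other neighbour of C2 is the bare ring oxygen O1, which leaves room for two ortho substituents.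
- Forward, no ring is formed (rings A, B and C are those of quercetin). The order is: catechol ketal, MOM on O7, pivalate on O3, prenyl on O5, Claisen–Cope shift of that prenyl to C8, MOM on O5, release of O3–H, twofold C–H prenylation of ring B, global deprotection.
- Stereochemistry: the target has no stereocentre and each olefin ends in two methyl groups, so nothing has to be controlled.

Key step: step 9

Remark: the target is read from its SMILES as 2',6',8-triprenylquercetin; flavonoid numbering is used, prenyl = 3-methylbut-2-enyl, MOM = methoxymethyl, Piv = pivaloyl.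

**Route**

Step 1
Reactants: 1 quercetin; 2 dichlorodiphenylmethane
Product: 3 3',4'-O-(diphenylmethylene)quercetin
Conditions: Ph2CCl2 (1.5 equiv), Ph2O, 175 °C, 30 min
Reagents that add atoms: dichlorodiphenylmethane (2), ClC(Cl)(c1ccccc1)c1ccccc1
Why: Ketalisation of a catechol with a geminal dichloride, in which only the 3',4'-diol of ring B can close a five-membered 1,3-benzodioxole, so the 3-, 5- and 7-hydroxyls stay free.

Step 2
Reactants: 3 3',4'-O-(diphenylmethylene)quercetin
Product: 4 7-O-MOM-3',4'-O-(diphenylmethylene)quercetin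
Conditions: MOMCl (1.1 equiv), K2CO3 (1.5 equiv), acetone, 0 °C to rt
Reagents that add atoms: chloromethyl methyl ether, COCCl
Why: Williamson-type O-alkylation at the most acidic hydroxyl: O7–H is a vinylogous acid through C4=O whereas O3–H and O5–H are hydrogen-bonded to that carbonyl, so one equivalent of the chloride should take O7 first.

Step 3
Reactants: 4 7-O-MOM-3',4'-O-(diphenylmethylene)quercetin
Product: 5 7-O-MOM-3-O-pivaloyl-3',4'-O-(diphenylmethylene)quercetin
Conditions: PivCl (1.2 equiv), Et3N (2 equiv), DMAP (0.1 equiv), CH2Cl2, 0 °C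
Reagents that add atoms: pivaloyl chloride, CC(C)(C)C(Cl)=O
Why: DMAP-catalysed acylation of the enolic 3-hydroxyl, the 5-hydroxyl being locked in a six-membered hydrogen bond to C4=O and left untouched under these mild conditions, as in the partial acylation of quercetin.

Step 4
Reactants: 5 7-O-MOM-3-O-pivaloyl-3',4'-O-(diphenylmethylene)quercetin; 6 prenyl bromide
Product: 7 5-O-prenyl-7-O-MOM-3-O-pivaloyl-3',4'-O-(diphenylmethylene)quercetin
Conditions: prenyl bromide (3 equiv), K2CO3 (3 equiv), dry DMF, 40 °C
Reagents that add atoms: prenyl bromide (6), CC(C)=CCBr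
Why: Williamson ether synthesis on the only hydroxyl left, with anhydrous carbonate basic enough to open the O5–H chelate while the pivalate, the MOM ether and the ketal should stay intact.

Step 5
Reactants: 7 5-O-prenyl-7-O-MOM-3-O-pivaloyl-3',4'-O-(diphenylmethylene)quercetin
Product: 10 8-prenyl-7-O-MOM-3-O-pivaloyl-3',4'-O-(diphenylmethylene)quercetin, via C6 reverse-prenyl dienone 8 (not isolated), via C8 prenyl dienone 9 (not isolated)
Conditions: Eu(fod)3 (10 mol%), NaHCO3, PhCl, 85 °C
Reagents that add atoms: none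
Why: Lewis-acid-promoted para-Claisen–Cope rearrangement, in which Eu(fod)3 held between O4 and O5 speeds the [3,3] shift of the ether to C6 (the only open ortho carbon) and the resulting dienone passes its 2-methylbut-3-en-2-yl group to C8 by a Cope [3,3] shift and enolises, the established way to 8-prenyl 5-hydroxyflavonoids.

Step 6
Reactants: 10 8-prenyl-7-O-MOM-3-O-pivaloyl-3',4'-O-(diphenylmethylene)quercetin
Product: 12 8-prenyl-5,7-di-O-MOM-3-O-pivaloyl-3',4'-O-(diphenylmethylene)quercetin, via sodium 5-phenoxide 11 (not isolated)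
Conditions: NaH (1.5 equiv), DMF, 0 °C; MOMCl (1.5 equiv), 0 °C to rt
Reagents that add atoms: chloromethyl methyl ether, COCCl
Why: Irreversible deprotonation breaks the O5–H to O4 chelate and the phenoxide is alkylated in a Williamson-type reaction, the pivalate meeting no nucleophile in dry DMF; the O5 acetal removes the second chelating site beside C4=O before the rhodium step.

Step 7
Reactants: 12 8-prenyl-5,7-di-O-MOM-3-O-pivaloyl-3',4'-O-(diphenylmethylene)quercetin
Product: 13 8-prenyl-5,7-di-O-MOM-3',4'-O-(diphenylmethylene)quercetin (3-hydroxyl free)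
Conditions: K2CO3 (1.5 equiv), MeOH/THF 1:1, rt, argon
Reagents that add atoms: none
Why: Base-mediated transesterification (methanolysis) of the enol pivalate, which leaves as the stabilised flavonolate, while the MOM ethers, the ketal and the prenyl group are inert to carbonate in methanol.

Step 8
Reactants: 14 2-methylbut-3-en-2-ol
Product: 16 methyl 2-methylbut-3-en-2-yl carbonate, via lithium 2-methylbut-3-en-2-olate 15 (not isolated)
Conditions: n-BuLi (1.05 equiv), THF, −78 °C; ClCO2Me (1.2 equiv), −78 °C to rt
Reagents that add atoms: methyl chloroformate, COC(Cl)=O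
Why: O-acylation of a preformed tertiary lithium alkoxide with a chloroformate, the standard preparation of tertiary allylic carbonates that acylate too slowly with amine bases.

Step 9
Reactants: 13 8-prenyl-5,7-di-O-MOM-3',4'-O-(diphenylmethylene)quercetin; 16 methyl 2-methylbut-3-en-2-yl carbonate
Product: 18 2',6',8-triprenyl-5,7-di-O-MOM-3',4'-O-(diphenylmethylene)quercetin, via 6'-monoprenylated flavonol 17 (not isolated)
Conditions: [Cp*RhCl2]2 (5 mol%), AgSbF6 (20 mol%), CsOAc (50 mol%), 16 (4 equiv), ClCH2CH2Cl, 70 °C, argon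
Reagents that add atoms: methyl 2-methylbut-3-en-2-yl carbonate (16), C=CC(C)(C)OC(=O)OC
Why: Proposed new method: CsOAc turns the 3-hydroxyl into an O3-bound enolate of cationic Cp*Rh (trivalent rhodium), acetate-assisted concerted metalation-deprotonation of C6'–H closes a six-membered rhodacycle (Rh, O3, C3, C2, C1', C6'), the vinyl group of 16 inserts into the aryl–rhodium bond with its CH2 end on the arene, and β-oxygen elimination of methyl carbonate (lost as CO2 and methanol) releases the linear prenyl group and trivalent rhodium without an oxidant; rotation about C2–C1' then lets the same cycle run at C2'–H and carries 17 on to 18. The closest known reactions are Cp*Rh- and Cp*Co-catalysed directed C–H allylations with allylic carbonates by insertion and β-oxygen elimination, and the hydroxyl- or enol-directed ortho C–H activation of 2-arylphenols and 2-aryl-1,3-dicarbonyl enols, but a flavonol enol has not been shown to direct a twofold C–H prenylation. No ring of the product is closed (the rhodacycles are transient) and no stereocentre arises, since each new olefin ends in two methyl groups. The step needs site selectivity for C2' and C6' and linear selectivity in the allyl transfer: only these two carbons lie within reach of a metal on O3, C5 bears a MOM ether so the C4 ketone has no peri C–H to activate, and C6, C5' and the C8 prenyl olefin have no director nearby, while insertion and β-oxygen elimination on the tertiary carbonate can only deliver the CH2-linked prenyl group. The second metalation at the flanked C2' should remain possible because the cyclic ketal holds O3' back in the ring plane and the first prenyl group can turn toward the unsubstituted O1.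

Step 10
Reactants: 18 2',6',8-triprenyl-5,7-di-O-MOM-3',4'-O-(diphenylmethylene)quercetin
Product: 19 petalostemumol G
Conditions: AcOH/H2O 4:1, 90 °C, argon
Reagents that add atoms: none
Why: Acid hydrolysis of the diaryl ketal (through the diphenyl-stabilised oxocarbenium ion) and of both MOM acetals, in an acid far weaker than the methanolic mineral acid that prenylated flavonoids survive during MOM removal, so the three trisubstituted olefins should not be protonated.

**Compound list**

1 | quercetin | O=c1c(O)c(-c2ccc(O)c(O)c2)oc2cc(O)cc(O)c12 | starting material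
2 | dichlorodiphenylmethane | ClC(Cl)(c1ccccc1)c1ccccc1 | starting material
3 | 3',4'-O-(diphenylmethylene)quercetin | O=c1c(O)c(-c2ccc3OC(c4ccccc4)(c4ccccc4)Oc3c2)oc2cc(O)cc(O)c12 | intermediate
4 | 7-O-MOM-3',4'-O-(diphenylmethylene)quercetin | O=c1c(O)c(-c2ccc3OC(c4ccccc4)(c4ccccc4)Oc3c2)oc2cc(OCOC)cc(O)c12 | intermediate
5 | 7-O-MOM-3-O-pivaloyl-3',4'-O-(diphenylmethylene)quercetin | O=c1c(OC(=O)C(C)(C)C)c(-c2ccc3OC(c4ccccc4)(c4ccccc4)Oc3c2)oc2cc(OCOC)cc(O)c12 | intermediate
6 | prenyl bromide (1-bromo-3-methylbut-2-ene) | CC(C)=CCBr | starting material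
7 | 5-O-prenyl-7-O-MOM-3-O-pivaloyl-3',4'-O-(diphenylmethylene)quercetin | O=c1c(OC(=O)C(C)(C)C)c(-c2ccc3OC(c4ccccc4)(c4ccccc4)Oc3c2)oc2cc(OCOC)cc(OCC=C(C)C)c12 | intermediate
8 | C6 (2-methylbut-3-en-2-yl) cyclohexadienone from the first [3,3] shift (C5 ketone, sp3 C6, racemic) | C=CC(C)(C)C1C(=O)C2=C(C=C1OCOC)OC(-c1ccc3OC(c4ccccc4)(c4ccccc4)Oc3c1)=C(OC(=O)C(C)(C)C)C2=O | intermediate (not isolated)
9 | C8 prenyl cyclohexadienone, keto tautomer of 10 (C5 ketone, sp3 C8, racemic) | CC(C)=CCC1C(OCOC)=CC(=O)C2=C1OC(-c1ccc3OC(c4ccccc4)(c4ccccc4)Oc3c1)=C(OC(=O)C(C)(C)C)C2=O | intermediate (not isolated)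
10 | 8-prenyl-7-O-MOM-3-O-pivaloyl-3',4'-O-(diphenylmethylene)quercetin (5-hydroxyl free) | CC(C)=CCc1c(OCOC)cc(O)c2c1oc(c(OC(=O)C(C)(C)C)c2=O)-c1ccc2OC(c3ccccc3)(c3ccccc3)Oc2c1 | intermediate
11 | sodium 5-phenoxide of 10 | CC(C)=CCc1c(OCOC)cc([O-])c2c1oc(c(OC(=O)C(C)(C)C)c2=O)-c1ccc2OC(c3ccccc3)(c3ccccc3)Oc2c1.[Na+] | intermediate (not isolated)
12 | 8-prenyl-5,7-di-O-MOM-3-O-pivaloyl-3',4'-O-(diphenylmethylene)quercetin | CC(C)=CCc1c(OCOC)cc(OCOC)c2c1oc(c(OC(=O)C(C)(C)C)c2=O)-c1ccc2OC(c3ccccc3)(c3ccccc3)Oc2c1 | intermediate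
13 | 8-prenyl-5,7-di-O-MOM-3',4'-O-(diphenylmethylene)quercetin (3-hydroxyl free) | CC(C)=CCc1c(OCOC)cc(OCOC)c2c1oc(c(O)c2=O)-c1ccc2OC(c3ccccc3)(c3ccccc3)Oc2c1 | intermediate
14 | 2-methylbut-3-en-2-ol | C=CC(C)(C)O | starting material
15 | lithium 2-methylbut-3-en-2-olate | C=CC(C)(C)[O-].[Li+] | intermediate (not isolated)
16 | methyl 2-methylbut-3-en-2-yl carbonate | C=CC(C)(C)OC(=O)OC | intermediate
17 | 6',8-diprenyl-5,7-di-O-MOM-3',4'-O-(diphenylmethylene)quercetin | CC(C)=CCc1c(OCOC)cc(OCOC)c2c1oc(c(O)c2=O)-c1cc2OC(c3ccccc3)(c3ccccc3)Oc2cc1CC=C(C)C | intermediate (not isolated)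
18 | 2',6',8-triprenyl-5,7-di-O-MOM-3',4'-O-(diphenylmethylene)quercetin | CC(C)=CCc1c(OCOC)cc(OCOC)c2c1oc(c(O)c2=O)-c1c(CC=C(C)C)cc2OC(c3ccccc3)(c3ccccc3)Oc2c1CC=C(C)C | intermediate
19 | petalostemumol G (2',6',8-triprenylquercetin) | CC(C)=CCc1cc(O)c(O)c(CC=C(C)C)c1-c1oc2c(CC=C(C)C)c(O)cc(O)c2c(=O)c1O | target

**Count and risks**

Total step count: 10. Longest linear sequence: 9 steps (steps 1 to 7, then 9 and 10); step 8 is a one-step side branch.

The three steps most likely to fail:

1. Step 9 (twofold enol-directed C–H prenylation). The catalyst may rest as the five-membered O3/O4 chelate and not turn over. The second metalation at the flanked C2' may stall at the monoprenylated stage. The tertiary carbonate may ionise under the cationic metal and alkylate O3 instead of carbon. Fallback, all by known reactions: the ring B prenyl groups are put in by cross-coupling on a ring B aldehyde and the flavonol is built around them. It sets out from 2 and 6 (with commercial isovanillin and 2,4,6-trihydroxyacetophenone) and rejoins the route at 18. Isovanillin is dibrominated (Br2, NaOAc, AcOH), its free hydroxyl steering bromine to the ortho and para carbons, to give 2,6-dibromo-3-hydroxy-4-methoxybenzaldehyde F1. Demethylation with BBr3 gives 2,6-dibromo-3,4-dihydroxybenzaldehyde F2. Ketalisation with 2 (Ph2O, 170 °C) gives 4,6-dibromo-2,2-diphenyl-1,3-benzodioxole-5-carbaldehyde F3. A twofold Stille coupling with tributyl(3-methylbut-2-enyl)stannane (Pd(PPh3)4, DMF, 100 °C) gives 4,6-bis(3-methylbut-2-enyl)-2,2-diphenyl-1,3-benzodioxole-5-carbaldehyde F4. In parallel, C-prenylation of 2,4,6-trihydroxyacetophenone with 6 (DBU, THF) gives 2,4,6-trihydroxy-3-(3-methylbut-2-enyl)acetophenone F5. MOMCl with i-Pr2NEt then protects the two hydroxyls that are not wedged between the acetyl and the prenyl group, giving 2-hydroxy-4,6-bis(methoxymethoxy)-3-(3-methylbut-2-enyl)acetophenone F6. Claisen–Schmidt condensation of F4 with F6 (KOH, EtOH) gives (E)-1-[2-hydroxy-4,6-bis(methoxymethoxy)-3-(3-methylbut-2-enyl)phenyl]-3-[4,6-bis(3-methylbut-2-enyl)-2,2-diphenyl-1,3-benzodioxol-5-yl]prop-2-en-1-one F7. Algar–Flynn–Oyamada oxidation (H2O2, NaOH, MeOH) closes ring C through the hydroxyl next to the prenyl group and installs the 3-hydroxyl, giving 18.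

2. Step 10 (global deprotection). Ketal hydrolysis may be slow, and prolonged heating in acid could then close a prenyl group onto a neighbouring freed hydroxyl (O7 with the C8 prenyl, O3' with the C2' prenyl) or let the freed catechol oxidise. Fallback: the two kinds of acetal are removed separately and the ketal by exchange instead of hydrolysis. It sets out from 18 and rejoins at 19. Methanolic HCl (3 M, MeOH/THF, rt), the usual conditions for MOM cleavage on prenylated flavonoids, gives 2',6',8-triprenyl-3',4'-O-(diphenylmethylene)quercetin F8. Transthioketalisation with propane-1,3-dithiol and ZnBr2 in CH2Cl2 at 0 °C then moves the diphenylmethylene unit onto sulfur as 2,2-diphenyl-1,3-dithiane and frees the catechol without water or heat, giving 19.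

3. Step 5 (Claisen–Cope shift). The rearrangement may stop after the first shift, leaving the 2-methylbut-3-en-2-yl group on C6, or the Lewis acid may cleave the prenyl ether back to the phenol. Fallback: C8 is functionalised by halogenation and cross-coupling. It sets out from 5 and rejoins at 12. O5 is alkylated first (NaH, MOMCl, DMF) to give 5,7-di-O-MOM-3-O-pivaloyl-3',4'-O-(diphenylmethylene)quercetin F9. With O5 alkylated, electrophilic iodination of 5,7-dioxygenated flavones goes to C8, so N-iodosuccinimide in DMF should give 8-iodo-5,7-di-O-MOM-3-O-pivaloyl-3',4'-O-(diphenylmethylene)quercetin F10. Stille coupling with tributyl(3-methylbut-2-enyl)stannane (Pd(PPh3)4, DMF, 90 °C) then gives 12.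

**Further compounds**

F1 | step 9 | 2,6-dibromo-3-hydroxy-4-methoxybenzaldehyde | O=Cc1c(Br)cc(OC)c(O)c1Br
F2 | step 9 | 2,6-dibromo-3,4-dihydroxybenzaldehyde | O=Cc1c(Br)cc(O)c(O)c1Br
F3 | step 9 | 4,6-dibromo-2,2-diphenyl-1,3-benzodioxole-5-carbaldehyde | O=Cc1c(Br)cc2OC(c3ccccc3)(c3ccccc3)Oc2c1Br
F4 | step 9 | 4,6-bis(3-methylbut-2-enyl)-2,2-diphenyl-1,3-benzodioxole-5-carbaldehyde | O=Cc1c(CC=C(C)C)cc2OC(c3ccccc3)(c3ccccc3)Oc2c1CC=C(C)C
F5 | step 9 | 2,4,6-trihydroxy-3-(3-methylbut-2-enyl)acetophenone | CC(=O)c1c(O)cc(O)c(CC=C(C)C)c1O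
F6 | step 9 | 2-hydroxy-4,6-bis(methoxymethoxy)-3-(3-methylbut-2-enyl)acetophenone | CC(=O)c1c(OCOC)cc(OCOC)c(CC=C(C)C)c1O
F7 | step 9 | (E)-1-[2-hydroxy-4,6-bis(methoxymethoxy)-3-(3-methylbut-2-enyl)phenyl]-3-[4,6-bis(3-methylbut-2-enyl)-2,2-diphenyl-1,3-benzodioxol-5-yl]prop-2-en-1-one | O=C(/C=C/c1c(CC=C(C)C)cc2OC(c3ccccc3)(c3ccccc3)Oc2c1CC=C(C)C)c1c(OCOC)cc(OCOC)c(CC=C(C)C)c1O
F8 | step 10 | 2',6',8-triprenyl-3',4'-O-(diphenylmethylene)quercetin | CC(C)=CCc1c(O)cc(O)c2c1oc(c(O)c2=O)-c1c(CC=C(C)C)cc2OC(c3ccccc3)(c3ccccc3)Oc2c1CC=C(C)C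
F9 | step 5 | 5,7-di-O-MOM-3-O-pivaloyl-3',4'-O-(diphenylmethylene)quercetin | O=c1c(OC(=O)C(C)(C)C)c(-c2ccc3OC(c4ccccc4)(c4ccccc4)Oc3c2)oc2cc(OCOC)cc(OCOC)c12
F10 | step 5 | 8-iodo-5,7-di-O-MOM-3-O-pivaloyl-3',4'-O-(diphenylmethylene)quercetin | O=c1c(OC(=O)C(C)(C)C)c(-c2ccc3OC(c4ccccc4)(c4ccccc4)Oc3c2)oc2c(I)c(OCOC)cc(OCOC)c12
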